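**Retrosynthetic overview**
- Target ⇒ global desilylation ⇒ Stille disconnection of the diene single bond into an (E)-iodovinyl cyclohexane (ring A) and a (Z)-γ-stannyl allylic alcohol carried on the epoxycyclohexene (ring B).
- Side-chain carbinol ⇒ Cornforth-controlled addition of a (Z)-2-stannylpropenyllithium (propyne plus hexamethylditin) to the ring B epoxy aldehyde.
- Ring B ⇒ Sharpless epoxidation of a C2-symmetric cis-3,6-disilyloxycyclohexa-1,4-diene-1,4-dimethanol ⇐ double selenoxide elimination ⇐ Noyori hydrogenation of dimethyl succinylsuccinate ⇐ cyclohexane-1,4-dione plus two equivalents of dimethyl carbonate.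
- Ring A ⇒ semipinacol 1,2-alkenyl shift onto the neopentylic ring carbon (inversion) ⇐ α-hydroxy ketone ⇐ conjugate methylation/Rubottom oxidation ⇐ CBS reduction of 2-methylcyclohex-2-enone.
- Ring order: both carbocycles are bought as six-membered rings; the only ring formed is the epoxide on ring B, before the fragments are joined.

Assumption: TBS = tert-butyldimethylsilyl (TBSO = its ether); the two ester-bearing ring carbons of 17–19 are epimer mixtures and are left open in the SMILES because step 11 flattens them.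

**Ring A fragment**

Step 1
Reactants: 1 2-methylcyclohex-2-en-1-one
Product: 2 (1R)-2-methylcyclohex-2-en-1-ol
Conditions: (S)-Me-CBS (10 mol%), BH3·SMe2, THF, −20 °C; MeOH
Reagents that add atoms: none
Why: Corey–Bakshi–Shibata reduction in which the substituted alkenyl carbon acts as the large group, so the (S)-oxazaborolidine delivers hydride to give the (1R) alcohol that becomes the ring A carbinol centre.

Step 2
Reactants: 2 (1R)-2-methylcyclohex-2-en-1-ol
Product: 3 tert-butyl(dimethyl){[(1R)-2-methylcyclohex-2-en-1-yl]oxy}silane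
Conditions: TBSCl, imidazole, DMF, 25 °C
Reagents that add atoms: tert-butyldimethylsilyl chloride, CC(C)(C)[Si](C)(C)Cl
Why: Standard silylation of a secondary allylic alcohol, which protects the carbinol against the oxidation that follows.

Step 3
Reactants: 3 tert-butyl(dimethyl){[(1R)-2-methylcyclohex-2-en-1-yl]oxy}silane
Product: 4 (4R)-4-(TBSO)-3-methylcyclohex-2-en-1-one
Conditions: Rh2(cap)4 (1 mol%), t-BuOOH, CH2Cl2, 25 °C
Reagents that add atoms: tert-butyl hydroperoxide, CC(C)(C)OO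
Why: Allylic C–H oxidation (Doyle conditions) at the ring CH2 next to the unsubstituted alkene carbon, the least hindered allylic position, gives the β-methyl enone without touching the silyloxy centre.

Step 4
Reactants: 4 (4R)-4-(TBSO)-3-methylcyclohex-2-en-1-one
Product: 6 (2S,4R)-4-(TBSO)-2-hydroxy-3,3-dimethylcyclohexan-1-one, via TMS enol ether 5 (not isolated)
Conditions: MeMgBr, CuBr·SMe2 (10 mol%), Me3SiCl, THF, −78 °C; then mCPBA, hexane, −15 °C; then 1 M HCl, THF, 0 °C
Reagents that add atoms: methylmagnesium bromide, C[Mg]Br; chlorotrimethylsilane, C[Si](C)(C)Cl (in 5 only); mCPBA, OOC(=O)c1cccc(Cl)c1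
Why: Copper-catalysed conjugate addition builds the gem-dimethyl carbon and traps the regiodefined enolate, and Rubottom oxidation of 5 occurs on the face anti to the pseudoaxial methyl and away from the equatorial TBSO group, so the new hydroxyl is trans to TBSO (2S).

Step 5
Reactants: 6 (2S,4R)-4-(TBSO)-2-hydroxy-3,3-dimethylcyclohexan-1-one; 7 [(E)-2-bromoethenyl]trimethylsilane
Product: 11 (2R,4R)-4-(TBSO)-3,3-dimethyl-2-[(E)-2-(trimethylsilyl)ethenyl]cyclohexan-1-one, via Grignard reagent 8 (not isolated), via magnesium diolate 9 (not isolated), via mesylate alkoxide 10 (not isolated)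
Conditions: 7, Mg, THF, 25 °C; 6, i-PrMgCl, THF–toluene, −78 °C, then 8, −78 → −20 °C; MsCl, Et3N (cat.), −40 °C; Et3Al, −40 → 0 °C
Reagents that add atoms: magnesium, [Mg] (in 8–10 only); isopropylmagnesium chloride, CC(C)[Mg]Cl (magnesium in 9–10 only); methanesulfonyl chloride, CS(=O)(=O)Cl (in 10 only)
Why: Proposed new method: a one-flask chelation-directed alkenylation, O-sulfonylation and 1,2-alkenyl shift (semipinacol rearrangement) that moves the vinyl group from the carbonyl carbon onto the neopentylic C2 — the chloromagnesium alkoxide of 6 chelates the ketone, so 8 adds equatorially on the face anti to the C2 oxygen (the axial face is shielded by the syn-axial C3 methyl) and 9 is the cis-diolate with the alkenyl group trans to O-2; MsCl (through sulfene) esterifies only the secondary alkoxide, and Et3Al then ionises the mesylate while the tertiary alkoxide pushes the antiperiplanar (trans-diaxial) alkenyl group across with inversion at C2, regenerating the ketone with the vinyl group equatorial and cis to TBSO (2R); epoxide closure is impossible because O-1 and the mesylate are cis, and the alkenyl group should migrate much faster than the ring CH2; the closest known reactions are the Suzuki–Tsuchihashi Et3Al-promoted pinacol-type rearrangement of β-mesyloxy alcohols and the Tiffeneau rearrangement of halohydrin magnesium salts, neither of which has been run as a single operation from a free α-hydroxy ketone or onto a ring carbon flanked by a quaternary centre.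

Step 6
Reactants: 11 (2R,4R)-4-(TBSO)-3,3-dimethyl-2-[(E)-2-(trimethylsilyl)ethenyl]cyclohexan-1-one
Product: 12 (2R,4R)-4-(TBSO)-2-[(E)-2-iodoethenyl]-3,3-dimethylcyclohexan-1-one
Conditions: NIS, (CF3)2CHOH, 0 °C
Reagents that add atoms: N-iodosuccinimide, O=C1CCC(=O)N1I
Why: ipso-Iododesilylation of an (E)-vinylsilane proceeds with retention of geometry, and no other alkene is present at this stage.

Step 7
Reactants: 12 (2R,4R)-4-(TBSO)-2-[(E)-2-iodoethenyl]-3,3-dimethylcyclohexan-1-one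
Product: 13 tert-butyl({(1R,3S)-3-[(E)-2-iodoethenyl]-2,2-dimethyl-4-methylidenecyclohexyl}oxy)dimethylsilane
Conditions: Cp2TiMe2, toluene, 65 °C
Reagents that add atoms: bis(cyclopentadienyl)dimethyltitanium Cp2TiMe2, [CH3-].[CH3-].[Ti+4].c1cc[cH-]c1.c1cc[cH-]c1
Why: Petasis methylenation is non-basic, so the enolisable α-stereocentre (already the more stable equatorial epimer) and the vinyl iodide survive.

**Ring B fragment**

Step 8
Reactants: 14 cyclohexane-1,4-dione; 15 dimethyl carbonate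
Product: 16 dimethyl 2,5-dihydroxycyclohexa-1,4-diene-1,4-dicarboxylate (dimethyl succinylsuccinate)
Conditions: 15 (2.2 equiv in total), NaH (4.4 equiv), THF, reflux; aq. HCl
Reagents that add atoms: dimethyl carbonate (second equivalent of 15), COC(=O)OC
Why: Double Claisen-type methoxycarbonylation, one dimethyl carbonate per ketone α-position, under reversible conditions funnels to the 2,5-isomer, whose two independent chelated β-keto ester enolates make it the thermodynamic sink.

Step 9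
Reactants: 16 dimethyl 2,5-dihydroxycyclohexa-1,4-diene-1,4-dicarboxylate
Product: 17 dimethyl (2S,5S)-2,5-dihydroxycyclohexane-1,4-dicarboxylate
Conditions: RuCl2[(S)-BINAP] (0.5 mol%), H2 (80 atm), MeOH–CH2Cl2, 60 °C
Reagents that add atoms: none
Why: Noyori asymmetric hydrogenation of a β-keto ester through its keto tautomers with (S)-BINAP sets both carbinols (S), the same sense as for 2-(methoxycarbonyl)cycloalkanones, and two like-configured centres give the cis, C2-symmetric ring B diol once the ester-bearing carbons are flattened.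

Step 10
Reactants: 17 dimethyl (2S,5S)-2,5-dihydroxycyclohexane-1,4-dicarboxylate
Product: 18 dimethyl (2S,5S)-2,5-bis(TBSO)cyclohexane-1,4-dicarboxylate
Conditions: TBSCl, imidazole, DMF, 40 °C
Reagents that add atoms: tert-butyldimethylsilyl chloride, CC(C)(C)[Si](C)(C)Cl
Why: Standard silylation of β-hydroxy esters, chosen so that the later epoxidation is steered to the opposite ring face.

Step 11
Reactants: 18 dimethyl (2S,5S)-2,5-bis(TBSO)cyclohexane-1,4-dicarboxylate
Product: 20 dimethyl (3S,6S)-3,6-bis(TBSO)cyclohexa-1,4-diene-1,4-dicarboxylate, via bis-selenide 19 (not isolated)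
Conditions: LiN(i-Pr)2 (2.4 equiv), THF, −78 °C; PhSeBr; then H2O2, pyridine, CH2Cl2, 0 → 25 °C
Reagents that add atoms: benzeneselenenyl bromide, Br[Se]c1ccccc1 (in 19 only)
Why: Ester-enolate selenenylation followed by selenoxide syn-elimination, which avoids the oxygen-bearing carbon, so both C=C bonds form toward the CH2 groups and the two scrambled α-centres disappear.

Step 12
Reactants: 20 dimethyl (3S,6S)-3,6-bis(TBSO)cyclohexa-1,4-diene-1,4-dicarboxylate
Product: 21 [(3S,6S)-3,6-bis(TBSO)cyclohexa-1,4-diene-1,4-diyl]dimethanol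
Conditions: i-Bu2AlH, CH2Cl2, −78 → −20 °C
Reagents that add atoms: none
Why: 1,2-Reduction of both conjugated esters by i-Bu2AlH gives the bis-allylic diol without touching the silyl ethers.

Step 13
Reactants: 21 [(3S,6S)-3,6-bis(TBSO)cyclohexa-1,4-diene-1,4-diyl]dimethanol
Product: 22 [(3S,6S)-3,6-bis(TBSO)-4-(TBSO-methyl)cyclohexa-1,4-dien-1-yl]methanol
Conditions: NaH (1.0 equiv), THF, 0 °C; TBSCl (1.0 equiv)
Reagents that add atoms: tert-butyldimethylsilyl chloride, CC(C)(C)[Si](C)(C)Cl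
Why: Monosilylation through the sparingly soluble mono-sodium alkoxide of a symmetric diol (McDougal protocol); the two hydroxymethyl groups are homotopic, so only one mono-ether can form.

Step 14
Reactants: 22 [(3S,6S)-3,6-bis(TBSO)-4-(TBSO-methyl)cyclohexa-1,4-dien-1-yl]methanol
Product: 23 [(1S,2S,5R,6S)-2,5-bis(TBSO)-4-(TBSO-methyl)-7-oxabicyclo[4.1.0]hept-3-en-1-yl]methanol
Conditions: Ti(OiPr)4 (10 mol%), L-(+)-diethyl tartrate (12 mol%), t-BuOOH, 4 Å MS, CH2Cl2, −20 °C
Reagents that add atoms: tert-butyl hydroperoxide, CC(C)(C)OO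
Why: Sharpless asymmetric epoxidation of the only free allylic alcohol; the face chosen by L-(+)-tartrate is also the face anti to both silyloxy groups (matched pair), which sets the two epoxide carbons.

Step 15
Reactants: 23 [(1S,2S,5R,6S)-2,5-bis(TBSO)-4-(TBSO-methyl)-7-oxabicyclo[4.1.0]hept-3-en-1-yl]methanol
Product: 24 (1S,2S,5R,6S)-2,5-bis(TBSO)-4-(TBSO-methyl)-7-oxabicyclo[4.1.0]hept-3-ene-1-carbaldehyde
Conditions: Dess–Martin periodinane, CH2Cl2, 0 → 25 °C
Reagents that add atoms: none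
Why: Dess–Martin oxidation of the epoxy alcohol; the aldehyde has no α-hydrogen and cannot epimerise.

**Linchpin and union**

Step 16
Reactants: 25 propyne
Product: 26 (Z)-prop-1-ene-1,2-diylbis(trimethylstannane)
Conditions: Me3SnSnMe3, Pd(PPh3)4 (2 mol%), THF, 60 °C, sealed tube
Reagents that add atoms: hexamethylditin, C[Sn](C)(C)[Sn](C)(C)C
Why: Palladium-catalysed syn-distannation of a terminal alkyne places the two tin atoms cis, which fixes the later (Z)-trisubstituted alkene.

Step 17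
Reactants: 26 (Z)-prop-1-ene-1,2-diylbis(trimethylstannane); 24 (1S,2S,5R,6S)-2,5-bis(TBSO)-4-(TBSO-methyl)-7-oxabicyclo[4.1.0]hept-3-ene-1-carbaldehyde
Product: 28 (1S,2Z)-1-[(1S,2S,5R,6S)-2,5-bis(TBSO)-4-(TBSO-methyl)-7-oxabicyclo[4.1.0]hept-3-en-1-yl]-3-(trimethylstannyl)but-2-en-1-ol, via vinyllithium 27 (not isolated)
Conditions: 26, MeLi, THF, −78 °C; then 24, −78 °C; H2O
Reagents that add atoms: methyllithium, C[Li] (lithium in 27 only)
Why: Tin–lithium exchange occurs at the less hindered terminal tin with retention, and the vinyllithium adds to the non-chelated epoxy aldehyde in the Cornforth/Felkin–Anh sense (C=O anti to the epoxide C–O, attack past the ring CH–OTBS hydrogen and not past the tied-back epoxide carbon), giving the anti epoxy alcohol with the (S) carbinol.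

Step 18
Reactants: 28 (1S,2Z)-1-[(1S,2S,5R,6S)-2,5-bis(TBSO)-4-(TBSO-methyl)-7-oxabicyclo[4.1.0]hept-3-en-1-yl]-3-(trimethylstannyl)but-2-en-1-ol; 13 tert-butyl({(1R,3S)-3-[(E)-2-iodoethenyl]-2,2-dimethyl-4-methylidenecyclohexyl}oxy)dimethylsilane
Product: 29 (1S,2Z,4E)-1-[(1S,2S,5R,6S)-2,5-bis(TBSO)-4-(TBSO-methyl)-7-oxabicyclo[4.1.0]hept-3-en-1-yl]-5-[(1S,3R)-3-(TBSO)-2,2-dimethyl-6-methylidenecyclohexyl]-3-methylpenta-2,4-dien-1-ol
Conditions: Pd2(dba)3 (5 mol%), AsPh3 (20 mol%), CuI (10 mol%), DMF, 40 °C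
Reagents that add atoms: none
Why: Stille coupling proceeds with retention at both alkenyl partners and so gives the (2Z,4E)-diene; the free hydroxyl and the epoxide are tolerated.

Step 19
Reactants: 29 (1S,2Z,4E)-1-[(1S,2S,5R,6S)-2,5-bis(TBSO)-4-(TBSO-methyl)-7-oxabicyclo[4.1.0]hept-3-en-1-yl]-5-[(1S,3R)-3-(TBSO)-2,2-dimethyl-6-methylidenecyclohexyl]-3-methylpenta-2,4-dien-1-ol
Product: 30 (1R,2S,5R,6S)-1-{(1S,2Z,4E)-1-hydroxy-5-[(1S,3R)-3-hydroxy-2,2-dimethyl-6-methylidenecyclohexyl]-3-methylpenta-2,4-dien-1-yl}-4-(hydroxymethyl)-7-oxabicyclo[4.1.0]hept-3-ene-2,5-diol (CNP0357844.1)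
Conditions: Bu4NF, AcOH, THF, 0 → 40 °C
Reagents that add atoms: none
Why: Buffered fluoride desilylation removes all four silyl ethers without acid (dienyl carbinol) or strong base (epoxy alcohol, Payne shift).

**Compound list**
1 | 2-methylcyclohex-2-en-1-one | CC1=CCCCC1=O | starting material
2 | (1R)-2-methylcyclohex-2-en-1-ol | CC1=CCCC[C@H]1O | intermediate
3 | tert-butyl(dimethyl){[(1R)-2-methylcyclohex-2-en-1-yl]oxy}silane | CC1=CCCC[C@H]1O[Si](C)(C)C(C)(C)C | intermediate
4 | (4R)-4-(TBSO)-3-methylcyclohex-2-en-1-one | CC1=CC(=O)CC[C@H]1O[Si](C)(C)C(C)(C)C | intermediate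
5 | tert-butyl(dimethyl){[(1R)-2,2-dimethyl-4-(trimethylsilyloxy)cyclohex-3-en-1-yl]oxy}silane | CC1(C)C=C(O[Si](C)(C)C)CC[C@H]1O[Si](C)(C)C(C)(C)C | intermediate
6 | (2S,4R)-4-(TBSO)-2-hydroxy-3,3-dimethylcyclohexan-1-one | O=C1CC[C@@H](O[Si](C)(C)C(C)(C)C)C(C)(C)[C@@H]1O | intermediate
7 | [(E)-2-bromoethenyl]trimethylsilane | C[Si](C)(C)/C=C/Br | starting material
8 | bromo[(E)-2-(trimethylsilyl)ethenyl]magnesium | C[Si](C)(C)/C=C/[Mg]Br | intermediate
9 | magnesium (1S,2S,4R)-4-(TBSO)-3,3-dimethyl-1-[(E)-2-(trimethylsilyl)ethenyl]cyclohexane-1,2-diolate | C[Si](C)(C)/C=C/[C@@]1([O-])CC[C@@H](O[Si](C)(C)C(C)(C)C)C(C)(C)[C@@H]1[O-].[Mg+2] | intermediate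
10 | magnesium chloride (1S,2S,4R)-4-(TBSO)-2-(methanesulfonyloxy)-3,3-dimethyl-1-[(E)-2-(trimethylsilyl)ethenyl]cyclohexan-1-olate | C[Si](C)(C)/C=C/[C@@]1([O-])CC[C@@H](O[Si](C)(C)C(C)(C)C)C(C)(C)[C@@H]1OS(C)(=O)=O.[Mg+2].[Cl-] | intermediate
11 | (2R,4R)-4-(TBSO)-3,3-dimethyl-2-[(E)-2-(trimethylsilyl)ethenyl]cyclohexan-1-one | O=C1CC[C@@H](O[Si](C)(C)C(C)(C)C)C(C)(C)[C@H]1/C=C/[Si](C)(C)C | intermediate
12 | (2R,4R)-4-(TBSO)-2-[(E)-2-iodoethenyl]-3,3-dimethylcyclohexan-1-one | O=C1CC[C@@H](O[Si](C)(C)C(C)(C)C)C(C)(C)[C@H]1/C=C/I | intermediate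
13 | tert-butyl({(1R,3S)-3-[(E)-2-iodoethenyl]-2,2-dimethyl-4-methylidenecyclohexyl}oxy)dimethylsilane | C=C1CC[C@@H](O[Si](C)(C)C(C)(C)C)C(C)(C)[C@H]1/C=C/I | intermediate
14 | cyclohexane-1,4-dione | O=C1CCC(=O)CC1 | starting material
15 | dimethyl carbonate | COC(=O)OC | starting material
16 | dimethyl 2,5-dihydroxycyclohexa-1,4-diene-1,4-dicarboxylate (dimethyl succinylsuccinate, bis-enol form) | COC(=O)C1=C(O)CC(C(=O)OC)=C(O)C1 | intermediate
17 | dimethyl (2S,5S)-2,5-dihydroxycyclohexane-1,4-dicarboxylate | COC(=O)C1C[C@H](O)C(C(=O)OC)C[C@@H]1O | intermediate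
18 | dimethyl (2S,5S)-2,5-bis(TBSO)cyclohexane-1,4-dicarboxylate | COC(=O)C1C[C@H](O[Si](C)(C)C(C)(C)C)C(C(=O)OC)C[C@@H]1O[Si](C)(C)C(C)(C)C | intermediate
19 | dimethyl (2S,5S)-2,5-bis(TBSO)-1,4-bis(phenylselanyl)cyclohexane-1,4-dicarboxylate | COC(=O)C1([Se]c2ccccc2)C[C@H](O[Si](C)(C)C(C)(C)C)C(C(=O)OC)([Se]c2ccccc2)C[C@@H]1O[Si](C)(C)C(C)(C)C | intermediate
20 | dimethyl (3S,6S)-3,6-bis(TBSO)cyclohexa-1,4-diene-1,4-dicarboxylate | COC(=O)C1=C[C@H](O[Si](C)(C)C(C)(C)C)C(C(=O)OC)=C[C@@H]1O[Si](C)(C)C(C)(C)C | intermediate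
21 | [(3S,6S)-3,6-bis(TBSO)cyclohexa-1,4-diene-1,4-diyl]dimethanol | OCC1=C[C@H](O[Si](C)(C)C(C)(C)C)C(CO)=C[C@@H]1O[Si](C)(C)C(C)(C)C | intermediate
22 | [(3S,6S)-3,6-bis(TBSO)-4-(TBSO-methyl)cyclohexa-1,4-dien-1-yl]methanol | OCC1=C[C@H](O[Si](C)(C)C(C)(C)C)C(CO[Si](C)(C)C(C)(C)C)=C[C@@H]1O[Si](C)(C)C(C)(C)C | intermediate
23 | [(1S,2S,5R,6S)-2,5-bis(TBSO)-4-(TBSO-methyl)-7-oxabicyclo[4.1.0]hept-3-en-1-yl]methanol | OC[C@]12O[C@H]1[C@H](O[Si](C)(C)C(C)(C)C)C(CO[Si](C)(C)C(C)(C)C)=C[C@@H]2O[Si](C)(C)C(C)(C)C | intermediate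
24 | (1S,2S,5R,6S)-2,5-bis(TBSO)-4-(TBSO-methyl)-7-oxabicyclo[4.1.0]hept-3-ene-1-carbaldehyde | O=C[C@]12O[C@H]1[C@H](O[Si](C)(C)C(C)(C)C)C(CO[Si](C)(C)C(C)(C)C)=C[C@@H]2O[Si](C)(C)C(C)(C)C | intermediate
25 | propyne | CC#C | starting material
26 | (Z)-prop-1-ene-1,2-diylbis(trimethylstannane) | C[Sn](C)(C)/C=C(/C)[Sn](C)(C)C | intermediate
27 | [(Z)-2-(trimethylstannyl)prop-1-en-1-yl]lithium | [Li]/C=C(/C)[Sn](C)(C)C | intermediate
28 | (1S,2Z)-1-[(1S,2S,5R,6S)-2,5-bis(TBSO)-4-(TBSO-methyl)-7-oxabicyclo[4.1.0]hept-3-en-1-yl]-3-(trimethylstannyl)but-2-en-1-ol | C[Sn](C)(C)/C(C)=C\[C@H](O)[C@]12O[C@H]1[C@H](O[Si](C)(C)C(C)(C)C)C(CO[Si](C)(C)C(C)(C)C)=C[C@@H]2O[Si](C)(C)C(C)(C)C | intermediate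
29 | (1S,2Z,4E)-1-[(1S,2S,5R,6S)-2,5-bis(TBSO)-4-(TBSO-methyl)-7-oxabicyclo[4.1.0]hept-3-en-1-yl]-5-[(1S,3R)-3-(TBSO)-2,2-dimethyl-6-methylidenecyclohexyl]-3-methylpenta-2,4-dien-1-ol | C=C1CC[C@@H](O[Si](C)(C)C(C)(C)C)C(C)(C)[C@H]1/C=C/C(C)=C\[C@H](O)[C@]12O[C@H]1[C@H](O[Si](C)(C)C(C)(C)C)C(CO[Si](C)(C)C(C)(C)C)=C[C@@H]2O[Si](C)(C)C(C)(C)C | intermediate
30 | (1R,2S,5R,6S)-1-{(1S,2Z,4E)-1-hydroxy-5-[(1S,3R)-3-hydroxy-2,2-dimethyl-6-methylidenecyclohexyl]-3-methylpenta-2,4-dien-1-yl}-4-(hydroxymethyl)-7-oxabicyclo[4.1.0]hept-3-ene-2,5-diol (CNP0357844.1) | C=C1CC[C@@H](O)C(C)(C)[C@H]1/C=C/C(C)=C\[C@H](O)[C@]12O[C@H]1[C@H](O)C(CO)=C[C@@H]2O | target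

**Totals**
Total step count: 19. Longest linear sequence: 11 steps (steps 8–15, then 17–19, from 14 to 30).

**Three steps most likely to fail**

Step 5 (the proposed new step). The hindered secondary alkoxide may resist sulfonylation, or the ring bond may migrate instead of the alkenyl group. The fallback is known chemistry and uses no rearrangement. It sets out from silyl enol ether 5, which is then isolated after the first stage of step 4. MeLi in THF cleaves 5 to the regiodefined lithium enolate F1. Palladium-catalysed α-alkenylation of this ketone enolate with bromide 7 [Pd2(dba)3, P(t-Bu)3, THF, 25–50 °C], followed by equilibration of the α-centre to the equatorial epimer, gives ketone 11, where the route is rejoined.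

Step 9. Compound 16 is almost fully enolised and sparingly soluble, so the hydrogenation may stall or stop at the mono-alcohol. The fallback sets out from 16 and reduces it biocatalytically (baker's yeast, or a commercial ketoreductase with NADPH recycled by glucose dehydrogenase, pH 7 buffer/DMSO, 30 °C). Whole-cell reduction of 2-oxocycloalkanecarboxylates is known to give the (S) carbinols. The route is rejoined at 17 and no new compound is formed (F0).

Step 17. Exchange at the wrong tin, or poor facial selectivity in the aldehyde addition, would erode the carbinol centre. The fallback sets out from 28 obtained as a mixture of carbinol epimers. Dess–Martin oxidation gives the stannyl enone F2, and reduction of F2 with Zn(BH4)2 (Et2O, −20 °C) follows. Zinc chelation between the ketone and the epoxide oxygen is the known route to anti epoxy alcohols from α,β-epoxy ketones, and it returns 28 as the single (1S) epimer.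

**Further compounds**
F1 | step 5 | lithium (4R)-4-(TBSO)-3,3-dimethylcyclohex-1-en-1-olate | CC1(C)C=C([O-])CC[C@H]1O[Si](C)(C)C(C)(C)C.[Li+]
F0 | step 9 | none | none
F2 | step 17 | (2Z)-1-[(1S,2S,5R,6S)-2,5-bis(TBSO)-4-(TBSO-methyl)-7-oxabicyclo[4.1.0]hept-3-en-1-yl]-3-(trimethylstannyl)but-2-en-1-one | C[Sn](C)(C)/C(C)=C\C(=O)[C@]12O[C@H]1[C@H](O[Si](C)(C)C(C)(C)C)C(CO[Si](C)(C)C(C)(C)C)=C[C@@H]2O[Si](C)(C)C(C)(C)C
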